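**Retrosynthetic overview**
- The only strategic bond is the C(α)–O(aryl) ether bond next to the ketone, which carries the sole stereocentre. It is cut to a racemic α-bromo ketone and (E)-4-propenylsyringol, joined by a catalytic enantioconvergent SN2 reaction with inversion on the (R)-bromide.
- The α-bromo ketone comes from 3',4',5'-trimethoxypropiophenone by α-bromination.
- The (E)-propenylphenol comes from 4-allyl-2,6-dimethoxyphenol by alkene isomerisation, so the E geometry is fixed before the stereocentre exists.
- No ring is formed. Both benzene rings are bought intact, and two one-step branches meet in the coupling step.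

Assumption: the SMILES reads as (S) at C-2 (O > C=O > CH3 > H). Step 3 is new, so the sense of induction of catalyst Q* must be confirmed in the first run by chiral HPLC and sign of rotation.

Catalyst Q* is 1-[3,5-bis(trifluoromethyl)benzyl]-9-deoxy-9-epi-9-{3-[3,5-bis(trifluoromethyl)phenyl]ureido}quinidinium or -quininium bromide. It belongs to a known catalyst family, is made separately from quinidine or quinine, and is not counted in the steps.

**Step 1**
Reactants: 1 1-(3,4,5-trimethoxyphenyl)propan-1-one
Product: 2 rac-2-bromo-1-(3,4,5-trimethoxyphenyl)propan-1-one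
Conditions: CuBr2 (2.1 equiv), EtOAc/CHCl3 1:1, reflux, 3 h
Reagents that add atoms: copper(II) bromide, Br[Cu]Br
Why: Heterogeneous CuBr2 α-bromination of a ketone goes through the copper-bound enol, stops at the monobromide and leaves the acyl-deactivated trimethoxyarene untouched; the new stereocentre is deliberately formed racemic.

**Step 2**
Reactants: 3 4-allyl-2,6-dimethoxyphenol (methoxyeugenol)
Product: 4 (E)-2,6-dimethoxy-4-(prop-1-en-1-yl)phenol
Conditions: RuHCl(CO)(PPh3)3 (1 mol%), PhMe, 80 °C, Ar, 4 h; residual Z isomer removed on AgNO3–silica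
Reagents that add atoms: none
Why: Ru–H alkene isomerisation (hydrometallation/β-hydride elimination) moves the C=C into conjugation with the arene and gives the thermodynamically preferred E-styrene (about 95:5); no stereocentre is involved.

**Step 3**
Reactants: 2 rac-2-bromo-1-(3,4,5-trimethoxyphenyl)propan-1-one (1.5 equiv); 4 (E)-2,6-dimethoxy-4-(prop-1-en-1-yl)phenol
Product: 6 (S)-2-[2,6-dimethoxy-4-((E)-prop-1-en-1-yl)phenoxy]-1-(3,4,5-trimethoxyphenyl)propan-1-one, via potassium aryloxide 5 (not isolated)
Conditions: Q* (10 mol%; pseudo-enantiomer chosen for the (S) product), powdered K2CO3 (1.5 equiv), degassed PhMe (0.05 M), Ar, –20 °C; 4 added over 10 h, then 36 h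
Reagents that add atoms: none
Why: Proposed new method: enantioconvergent SN2 O-alkylation of a phenol with a racemic secondary α-bromo aryl ketone under bifunctional chiral ammonium/urea phase-transfer catalysis, run as a dynamic kinetic resolution; solid 5 enters toluene only as the chiral ion pair Q*+ ArO–, in which urea N–H and N+–C–H contacts hold the oxide and the cationic face docks the C=O/C–Br dipole, so the uncatalysed background is negligible; this ion pair displaces bromide from (R)-2 with inversion to give (S)-6 faster than it attacks (S)-2, because the bulky 2,6-dimethoxyaryloxide must pass H rather than CH3 against the catalyst wall; Q*+ Br– (degenerate bromide exchange, fast at an α-keto carbon) and reversible enolisation keep 2 racemic, and slow addition of the hindered phenol plus excess 2 keeps substitution slower than racemisation; the tertiary α-C–H of 6 is not enolised at a relevant rate by solid K2CO3 at –20 °C; the racemic K2CO3 Williamson coupling of this type of partner is reliable, and the closest known asymmetric reaction types are enantioconvergent displacement of racemic α-bromo ketones by fluoride under hydrogen-bonding phase-transfer catalysis and the chiral-ammonium-catalysed intramolecular α-aryloxylation (oxidative cycloetherification) of keto phenols.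

**Compound list**
1 | 1-(3,4,5-trimethoxyphenyl)propan-1-one | CCC(=O)c1cc(OC)c(OC)c(OC)c1 | starting material
2 | rac-2-bromo-1-(3,4,5-trimethoxyphenyl)propan-1-one | CC(Br)C(=O)c1cc(OC)c(OC)c(OC)c1 | intermediate
3 | 4-allyl-2,6-dimethoxyphenol | C=CCc1cc(OC)c(O)c(OC)c1 | starting material
4 | (E)-2,6-dimethoxy-4-(prop-1-en-1-yl)phenol | C/C=C/c1cc(OC)c(O)c(OC)c1 | intermediate
5 | potassium (E)-2,6-dimethoxy-4-(prop-1-en-1-yl)phenolate (not isolated) | C/C=C/c1cc(OC)c([O-])c(OC)c1.[K+] | intermediate
6 | (S)-2-[2,6-dimethoxy-4-((E)-prop-1-en-1-yl)phenoxy]-1-(3,4,5-trimethoxyphenyl)propan-1-one | C/C=C/c1cc(OC)c(O[C@@H](C)C(=O)c2cc(OC)c(OC)c(OC)c2)c(OC)c1 | target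

Total step count: 3. Longest linear sequence: 2 (1 → 2 → 6 or 3 → 4 → 6).

**Steps most likely to fail**

*Step 3 (the new step).*
- Risks: the selectivity between (R)-2 and (S)-2 may be too low, racemisation of 2 may be too slow, or the base may slowly erode the ee of 6.
- The fallback uses only known reaction types and stays metal-free and catalytic. It sets out from 1 and comes back to the route at 6, using 4 from step 2.
- Ketone 1 is silylated (TBSOTf, Et3N, CH2Cl2, 0 °C) to (Z)-tert-butyl(dimethyl){[1-(3,4,5-trimethoxyphenyl)prop-1-en-1-yl]oxy}silane F1.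
- Shi epoxidation of F1 (D-fructose-derived ketone 30 mol%, Oxone, K2CO3 buffer pH 10.5, MeCN/dimethoxymethane/H2O, 0 °C) attacks the same face as for trans-β-methylstyrene. It gives (2S,3R)-2-(tert-butyldimethylsilyloxy)-3-methyl-2-(3,4,5-trimethoxyphenyl)oxirane F2.
- F2 is hydrolysed on work-up (1 M HCl/THF) to (R)-2-hydroxy-1-(3,4,5-trimethoxyphenyl)propan-1-one F3.
- Mitsunobu etherification of F3 with 4 (PPh3, DIAD, PhMe, 0 °C) inverts C-2 and delivers 6.

*Step 2.*
- Risks: incomplete E selectivity, inhibition of the Ru–H catalyst by the free phenol, and air oxidation of the propenylphenol.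
- The fallback reverses the order of events. It sets out from 3 and comes back at 6.
- Phenol 3 is used directly in the step 3 protocol with 2. It reacts through potassium 4-allyl-2,6-dimethoxyphenolate F4 to give (S)-2-(4-allyl-2,6-dimethoxyphenoxy)-1-(3,4,5-trimethoxyphenyl)propan-1-one F5.
- With no acidic OH left, F5 is isomerised with the base-free bifunctional catalyst [CpRu(2-(di-isopropylphosphino)-4-tert-butyl-1-methylimidazole)(MeCN)]PF6 (2 mol%, acetone, rt). This catalyst is expected to move the terminal alkene by one position with very high E selectivity and to leave the α-stereocentre untouched, giving 6.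

*Step 1.*
- Risks: ring bromination of the trimethoxyarene or α,α-dibromination.
- The fallback separates enol formation from halogenation. It sets out from 1 and comes back at 2.
- Ketone 1 is converted (TMSOTf, Et3N, CH2Cl2, 0 °C) into (Z)-trimethyl{[1-(3,4,5-trimethoxyphenyl)prop-1-en-1-yl]oxy}silane F6.
- F6 is brominated with one equivalent of NBS (THF, –78 °C), which reacts only at the enol ether carbon and gives 2.

**Further compounds**
F1 | step 3 | (Z)-tert-butyl(dimethyl){[1-(3,4,5-trimethoxyphenyl)prop-1-en-1-yl]oxy}silane | C/C=C(\O[Si](C)(C)C(C)(C)C)c1cc(OC)c(OC)c(OC)c1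
F2 | step 3 | (2S,3R)-2-(tert-butyldimethylsilyloxy)-3-methyl-2-(3,4,5-trimethoxyphenyl)oxirane | C[C@H]1O[C@]1(O[Si](C)(C)C(C)(C)C)c2cc(OC)c(OC)c(OC)c2
F3 | step 3 | (R)-2-hydroxy-1-(3,4,5-trimethoxyphenyl)propan-1-one | C[C@@H](O)C(=O)c1cc(OC)c(OC)c(OC)c1
F4 | step 2 | potassium 4-allyl-2,6-dimethoxyphenolate | C=CCc1cc(OC)c([O-])c(OC)c1.[K+]
F5 | step 2 | (S)-2-(4-allyl-2,6-dimethoxyphenoxy)-1-(3,4,5-trimethoxyphenyl)propan-1-one | C=CCc1cc(OC)c(O[C@@H](C)C(=O)c2cc(OC)c(OC)c(OC)c2)c(OC)c1
F6 | step 1 | (Z)-trimethyl{[1-(3,4,5-trimethoxyphenyl)prop-1-en-1-yl]oxy}silane | C/C=C(\O[Si](C)(C)C)c1cc(OC)c(OC)c(OC)c1
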